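(Readings and results were computed for substances that don't exist, noise included.)

You are asked what stands in the flask after 5.0 d: how much product and how much quenched substrate.

1. concentration of product at 5.0 d, in mM
2. concentration of quenched substrate at 5.0 d, in mM

| setting | zeta | theta | flask |
|---|---|---|---|
| electrophile | 19 mM | 19 mM | 19 mM |
| solid nucleophile | 22.8 mM | 15 mM | 22.8 mM |
| protic impurity | 1.9 mM | 1.9 mM | 1.90 mM |
| remark | the very flask that is asked about, followed so far | run made earlier |  |
| time |  |  | 5.0 d |

| run | time / h | product / % | quenched substrate / % |
|---|---|---|---|
| zeta | 1.50 | 0 | 2.1 |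
| zeta | 3.00 | 1.0 | 2.9 |
| zeta | 6.00 | 1.2 | 3.4 |
| zeta | 12.0 | 1.7 | 6.3 |
| zeta | 20.0 | 3.3 | 7.0 |
| theta | 4.00 | 0.5 | 3.4 |
| theta | 8.00 | 0.6 | 4.1 |
| theta | 15.0 | 1.4 | 8.0 |
| theta | 25.0 | 3.7 | 9.1 |
| theta | 50.0 | 4.8 | 10.4 |

(standard deviation of a reading: 1 percentage point)

- the numbers in the tables scatter by 1 percentage point (one standard deviation)
- at the start none of the solid nucleophile is in solution

Take the time scales in turn, starting with the step to quenched substrate. The charge of protic impurity allows 10.0% of the electrophile to become quenched substrate. Zeta reads 6.3% by 12.0 h and theta 10.4% by 50.0 h, so I give this step a time scale near 12.0 h, far shorter than the asked time. The impurity is the limiting reagent of this step, so for the asked flask I put c(quenched substrate) at its charge, 1.90 mM.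

After its lag, theta's product gains a fraction 0.00100 /h of the charged electrophile between 8.00 h and 50.0 h. Zeta's 3.3% at 20.0 h lies between theta's 1.4% at 15.0 h and 3.7% at 25.0 h, so its extra solid shows nothing within the scatter.

Call the product clock the time in which this rate uses up the electrophile the quench leaves: 900 h, a pseudo-first-order time constant. It is longer than the asked time, so I stay on the straight line: c(product) = (c(electrophile) − c(protic impurity))·t/τ = 2.28 mM.

The forecast gives 1.6 mM of product, less than my figure, and 1.85 mM of quenched substrate, close to mine; it notes that “theta's last interval is noisy and may be slowing”.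

The simulation gives 2.36 mM of product and 1.90 mM of quenched substrate in the asked flask.

    electrophile + protic impurity → quenched substrate (k = 4.90 /M/h)
    solid nucleophile ⇌ nucleophile, rate k2*(cs2 - [nucleophile]) while solid is left; crystals form when [nucleophile] > cs2 (solubility = 0.650 mM, k = 0.0940 /h)
    nucleophile + acid set free ⇌ protonated nucleophile, settled at all times (K = 2400 /M)
    electrophile + nucleophile → acid set free + product (k = 3.90 /M/h)

In the asked flask the quench ran while protic impurity was there, with half its turnover done by 0.320 d and 88% by 1.00 d. The product step ran alongside and after it, with nucleophile at 0.330 mM at 2.50 d and 0.342 mM at 5.00 d, and c(product) went from 1.16 mM at 2.50 d to twice that at 5.00 d, against the clock's 2.28 mM.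

In a neighbour of the asked flask with 4.8 mM of protic impurity, the cap is that charge and the clock gives 1.89 mM of product. The computed neighbour holds 4.80 mM of quenched substrate and 2.13 mM of product.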